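The benzene ring (C1'–C6') is treated as a dehydrogenated 5-alkylcyclohexane-1,3-dione. The 1,3,5-pattern of side chain (C1'), OH (C3') and OMe (C5') maps onto the dione, and its two carbonyl oxygens become the aryl oxygens. In one flask the key step adds dimethyl malonate to the β-carbon of enone 13 (C1'–C6') and closes the methyl-ketone enolate onto a malonate ester (C4'–C5'), creating carbocycle 16. Precursor 13 is an (E)-methyl enone that already carries C2 (R, OTBS) and C8 (S, OBn). Mono-O-methylation, C2 acetylation before any phenol exists, and late dehydrogenation then give the OH/OMe difference without desymmetrising a resorcinol.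

Key step: step 8

Remark: locants C1–C13 (chain, C1 = benzylic CH2) and C1'–C6' (arene) are those of the target, which is (2R,8S). Ring stereocentres that vanish on aromatisation arise as mixtures and are left open in the SMILES.

Step 1
Reactants: 1 (±)-1,2-epoxyheptane
Product: 2 (S)-1,2-epoxyheptane
Conditions: (S,S)-[N,N'-bis(3,5-di-tert-butylsalicylidene)cyclohexane-1,2-diaminato]cobalt acetate (trivalent cobalt, 0.5 mol%), H2O (0.55 equiv), neat, 0 °C → rt; distillation
Reagents that add atoms: none
Why: Hydrolytic kinetic resolution: the (S,S)-catalyst hydrates the (R)-enantiomer far faster, so the unreacted (S)-epoxide, which already holds the C8 configuration, should remain in high enantiomeric purity and distil away from the diol.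

Step 2
Reactants: 2 (S)-1,2-epoxyheptane; 3 6-bromohex-1-ene
Product: 5 (6S)-tridec-12-en-6-ol, via hex-5-enylmagnesium bromide 4 (not isolated)
Conditions: 3, Mg, THF, rt; then CuI (10 mol%), 2, THF, −30 → 0 °C; aq NH4Cl
Reagents that add atoms: none
Why: Copper-catalysed Grignard opening of a terminal epoxide is an SN2 attack at the unsubstituted carbon (future C7), so the C8–O bond and its (S) configuration are untouched while C2–C6 are brought in at once.

Step 3
Reactants: 5 (6S)-tridec-12-en-6-ol
Product: 6 {[(6S)-tridec-12-en-6-yloxy]methyl}benzene (C8 benzyl ether)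
Conditions: NaH, BnBr, Bu4NI (cat.), THF, 0 °C → rt
Reagents that add atoms: benzyl bromide, BrCc1ccccc1
Why: Williamson ether synthesis on the sodium alkoxide; the alkyl benzyl ether tolerates every later reagent and leaves only by hydrogenolysis in the last step.

Step 4
Reactants: 6 C8 benzyl ether
Product: 8 (7S)-7-(benzyloxy)dodecanal, via secondary ozonide 7 (not isolated)
Conditions: O3, CH2Cl2, −78 °C (stop at first blue tinge); Me2S, −78 °C → rt
Reagents that add atoms: ozone, [O-][O+]=O
Why: Ozonolysis with reductive work-up cleaves the only C=C bond to the C2 aldehyde, because the alkene reacts far faster than the benzyl ether at low temperature.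

Step 5
Reactants: 8 (7S)-7-(benzyloxy)dodecanal
Product: 10 (4R,10S)-10-(benzyloxy)pentadec-1-en-4-ol, via homoallyl borinate 9 (not isolated)
Conditions: (−)-B-allyldiisopinocampheylborane (isopinocampheyl groups of the (+)-α-pinene series), Et2O, −78 °C; then 3 M NaOH, 30% H2O2, 0 °C → rt
Reagents that add atoms: (−)-B-allyldiisopinocampheylborane, C=CCB([C@@H]1C[C@@H]2C[C@H]([C@H]1C)C2(C)C)[C@@H]1C[C@@H]2C[C@H]([C@H]1C)C2(C)C
Why: Brown asymmetric allylboration through a closed chair (Zimmerman–Traxler) transition state, in which the isopinocampheyl groups of this series deliver allyl to the Si face of an unbranched aliphatic aldehyde and so set C2 as (R) under reagent control, independent of the remote C8.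

Step 6
Reactants: 10 (4R,10S)-10-(benzyloxy)pentadec-1-en-4-ol
Product: 11 {[(4R,10S)-10-(benzyloxy)pentadec-1-en-4-yl]oxy}(tert-butyl)dimethylsilane
Conditions: TBSCl, imidazole, DMF, rt
Reagents that add atoms: tert-butyldimethylsilyl chloride, CC(C)(C)[Si](C)(C)Cl
Why: Imidazole-promoted silyl ether formation caps the C2 hydroxyl so that it can neither lactonise onto a malonate ester nor fragment by vinylogous retro-aldol in step 8, and TBS is chosen because the methanolic acid of step 10 removes it without an extra step.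

Step 7
Reactants: 11 C2 silyl ether; 12 methyl vinyl ketone
Product: 13 (3E,6R,12S)-12-(benzyloxy)-6-[(tert-butyldimethylsilyl)oxy]heptadec-3-en-2-one
Conditions: 12 (3 equiv), second-generation Grubbs catalyst (H2IMes)(PCy3)Cl2Ru=CHPh (3 mol%), CH2Cl2, 40 °C
Reagents that add atoms: none
Why: Olefin cross-metathesis between an easily dimerising terminal alkene and an electron-poor enone partner favours the cross product, gives the (E)-enone under thermodynamic control and is driven by loss of ethylene.

Step 8
Reactants: 13 (E)-enone; 14 dimethyl malonate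
Product: 16 methyl 6-{(2R,8S)-8-(benzyloxy)-2-[(tert-butyldimethylsilyl)oxy]tridecyl}-2,4-dioxocyclohexane-1-carboxylate (ring epimers; largely enolised), via Michael adduct 15 (not isolated)
Conditions: 14 (1.5 equiv) + NaOMe (1.2 equiv), MeOH, 0 °C, premixed; add 13, 0 °C → rt until 13 is consumed; then reflux; cold 1 M HCl to pH 3–4
Reagents that add atoms: none
Why: Sodium dimethyl malonate adds 1,4 to 13 (Michael addition, C1'–C6'); proton transfer then supplies a small share of the methyl-ketone enolate, which attacks one malonate ester and expels methoxide (intramolecular Claisen condensation, C4'–C5'), and immediate deprotonation of the acidic β-dicarbonyl product pulls all equilibria forward. This is the classical malonate–enone Michael–Claisen annulation that leads to 5-alkylcyclohexane-1,3-diones. The single ring closes in the favoured 6-(enolendo)-exo-trig mode, since both enolate carbons (C3', C4') end up inside the ring while the attacked ester C=O is exocyclic. The two new ring stereocentres (C1', C6') are uncontrolled and need no control, because C6' is lost on decarboxylation and C1' on aromatisation, while C2 and C8 are not touched. The step needs 1,4- over 1,2-addition (secured by the soft stabilised carbanion), closure from CH3 and not from the internal CH2 (which could only give a four-membered ring), and Michael addition faster than γ-deprotonation, which would expel the C2 silyloxy group through the dienolate. Premixing the base with excess malonate leaves no free methoxide while enone is present, and heat is applied only after the enone is gone.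

Step 9
Reactants: 16 keto ester
Product: 18 5-{(2R,8S)-8-(benzyloxy)-2-[(tert-butyldimethylsilyl)oxy]tridecyl}cyclohexane-1,3-dione, via β-keto acid 17 (not isolated)
Conditions: NaOH (3 equiv), MeOH–H2O, 60 °C; 1 M HCl to pH 3, 0 °C; extract; toluene, 80 °C
Reagents that add atoms: none
Why: Ester saponification followed by thermal β-keto acid decarboxylation through the cyclic six-membered transition state removes C6' as a stereocentre, and any silyl ether lost on the way converges with the main material in step 10.

Step 10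
Reactants: 18 dione
Product: 20 5-[(2R,8S)-8-(benzyloxy)-2-hydroxytridecyl]-3-methoxycyclohex-2-en-1-one (C1' epimers), via silylated methyl enol ether 19 (not isolated)
Conditions: HCl (0.3 M in MeOH), rt; NaHCO3 quench
Reagents that add atoms: methanol, CO
Why: Acid-catalysed enol etherification (vinylogous Fischer esterification) stops at the conjugated mono methyl ether, either carbonyl leads to the same arene, and the same acid methanolyses the secondary TBS ether at the Si–O bond so that C2 keeps its configuration.

Step 11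
Reactants: 20 hydroxy enol ether
Product: 21 (2R,8S)-8-(benzyloxy)-1-(3-methoxy-5-oxocyclohex-3-en-1-yl)tridecan-2-yl acetate
Conditions: Ac2O, pyridine, DMAP (cat.), CH2Cl2, rt
Reagents that add atoms: acetic anhydride, CC(=O)OC(C)=O
Why: DMAP-catalysed O-acylation of the only free hydroxyl needs no chemoselectivity because no phenol exists yet, and it does not touch the C2–O bond.

Step 12
Reactants: 21 acetate
Product: 24 (2R,8S)-8-(benzyloxy)-1-(3-hydroxy-5-methoxyphenyl)tridecan-2-yl acetate, via silyloxydiene 22 (not isolated), via aryl trimethylsilyl ether 23 (not isolated)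
Conditions: TMSOTf (1.3 equiv), Et3N (2.5 equiv), CH2Cl2, 0 °C; pentane, cold aq NaHCO3 wash, concentrate; DDQ (1.05 equiv), 2,4,6-collidine, CH2Cl2, 0 °C; then 1 M HCl–THF, rt
Reagents that add atoms: none
Why: Soft enolisation of the Lewis-basic vinylogous ester (the method used for 1-alkoxy-3-silyloxy dienes) outruns that of the acetate, and quinone dehydrogenation then takes the C1'–H hydride to give an arenium ion stabilised by both oxygens, which loses a C6' proton; a regioisomeric diene would converge on the same arene, and the labile aryl silyl ether falls off in the acid wash.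

Step 13
Reactants: 24 phenol benzyl ether
Product: 25 (2R,8S)-8-hydroxy-1-(3-hydroxy-5-methoxyphenyl)tridecan-2-yl acetate (target)
Conditions: H2 (1 atm), Pd/C (10 wt%), EtOAc, rt
Reagents that add atoms: none
Why: Catalytic hydrogenolysis cleaves the alkyl benzyl ether at its benzylic C–O bond, whereas the C2 acetate is homobenzylic and stays, as do the arene, the methyl ether and both stereocentres.

Compound list
1 | (±)-1,2-epoxyheptane (2-pentyloxirane) | CCCCCC1CO1 | starting material
2 | (S)-1,2-epoxyheptane | CCCCC[C@H]1CO1 | intermediate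
3 | 6-bromohex-1-ene | C=CCCCCBr | starting material
4 | hex-5-enylmagnesium bromide | C=CCCCC[Mg]Br | intermediate
5 | (6S)-tridec-12-en-6-ol | CCCCC[C@H](O)CCCCCC=C | intermediate
6 | {[(6S)-tridec-12-en-6-yloxy]methyl}benzene | CCCCC[C@H](OCc1ccccc1)CCCCCC=C | intermediate
7 | 3-[(6S)-6-(benzyloxy)undecyl]-1,2,4-trioxolane (ring epimers) | CCCCC[C@H](OCc1ccccc1)CCCCCC1OCOO1 | intermediate
8 | (7S)-7-(benzyloxy)dodecanal | CCCCC[C@H](OCc1ccccc1)CCCCCC=O | intermediate
9 | (4R,10S)-10-(benzyloxy)pentadec-1-en-4-yl diisopinocampheylborinate | CCCCC[C@H](OCc1ccccc1)CCCCC[C@H](CC=C)OB([C@@H]1C[C@@H]2C[C@H]([C@H]1C)C2(C)C)[C@@H]1C[C@@H]2C[C@H]([C@H]1C)C2(C)C | intermediate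
10 | (4R,10S)-10-(benzyloxy)pentadec-1-en-4-ol | CCCCC[C@H](OCc1ccccc1)CCCCC[C@H](CC=C)O | intermediate
11 | {[(4R,10S)-10-(benzyloxy)pentadec-1-en-4-yl]oxy}(tert-butyl)dimethylsilane | CCCCC[C@H](OCc1ccccc1)CCCCC[C@H](CC=C)O[Si](C)(C)C(C)(C)C | intermediate
12 | methyl vinyl ketone (but-3-en-2-one) | CC(=O)C=C | starting material
13 | (3E,6R,12S)-12-(benzyloxy)-6-[(tert-butyldimethylsilyl)oxy]heptadec-3-en-2-one | CCCCC[C@H](OCc1ccccc1)CCCCC[C@H](C/C=C/C(C)=O)O[Si](C)(C)C(C)(C)C | intermediate
14 | dimethyl malonate | COC(=O)CC(=O)OC | starting material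
15 | dimethyl 2-{(6R,12S)-12-(benzyloxy)-6-[(tert-butyldimethylsilyl)oxy]-2-oxoheptadecan-4-yl}propanedioate (C4 epimers) | CCCCC[C@H](OCc1ccccc1)CCCCC[C@H](CC(CC(C)=O)C(C(=O)OC)C(=O)OC)O[Si](C)(C)C(C)(C)C | intermediate
16 | methyl 6-{(2R,8S)-8-(benzyloxy)-2-[(tert-butyldimethylsilyl)oxy]tridecyl}-2,4-dioxocyclohexane-1-carboxylate (ring epimers) | CCCCC[C@H](OCc1ccccc1)CCCCC[C@H](CC1CC(=O)CC(=O)C1C(=O)OC)O[Si](C)(C)C(C)(C)C | intermediate
17 | 6-{(2R,8S)-8-(benzyloxy)-2-[(tert-butyldimethylsilyl)oxy]tridecyl}-2,4-dioxocyclohexane-1-carboxylic acid (ring epimers) | CCCCC[C@H](OCc1ccccc1)CCCCC[C@H](CC1CC(=O)CC(=O)C1C(=O)O)O[Si](C)(C)C(C)(C)C | intermediate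
18 | 5-{(2R,8S)-8-(benzyloxy)-2-[(tert-butyldimethylsilyl)oxy]tridecyl}cyclohexane-1,3-dione | CCCCC[C@H](OCc1ccccc1)CCCCC[C@H](CC1CC(=O)CC(=O)C1)O[Si](C)(C)C(C)(C)C | intermediate
19 | 5-{(2R,8S)-8-(benzyloxy)-2-[(tert-butyldimethylsilyl)oxy]tridecyl}-3-methoxycyclohex-2-en-1-one (ring epimers) | CCCCC[C@H](OCc1ccccc1)CCCCC[C@H](CC1CC(=O)C=C(OC)C1)O[Si](C)(C)C(C)(C)C | intermediate
20 | 5-[(2R,8S)-8-(benzyloxy)-2-hydroxytridecyl]-3-methoxycyclohex-2-en-1-one (ring epimers) | CCCCC[C@H](OCc1ccccc1)CCCCC[C@H](CC1CC(=O)C=C(OC)C1)O | intermediate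
21 | (2R,8S)-8-(benzyloxy)-1-(3-methoxy-5-oxocyclohex-3-en-1-yl)tridecan-2-yl acetate (ring epimers) | CCCCC[C@H](OCc1ccccc1)CCCCC[C@H](CC1CC(=O)C=C(OC)C1)OC(C)=O | intermediate
22 | (2R,8S)-8-(benzyloxy)-1-[5-methoxy-3-(trimethylsilyloxy)cyclohexa-2,4-dien-1-yl]tridecan-2-yl acetate (ring epimers) | CCCCC[C@H](OCc1ccccc1)CCCCC[C@H](CC1C=C(O[Si](C)(C)C)C=C(OC)C1)OC(C)=O | intermediate
23 | (2R,8S)-8-(benzyloxy)-1-[3-methoxy-5-(trimethylsilyloxy)phenyl]tridecan-2-yl acetate | CCCCC[C@H](OCc1ccccc1)CCCCC[C@H](Cc1cc(O[Si](C)(C)C)cc(OC)c1)OC(C)=O | intermediate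
24 | (2R,8S)-8-(benzyloxy)-1-(3-hydroxy-5-methoxyphenyl)tridecan-2-yl acetate | CCCCC[C@H](OCc1ccccc1)CCCCC[C@H](Cc1cc(O)cc(OC)c1)OC(C)=O | intermediate
25 | (2R,8S)-8-hydroxy-1-(3-hydroxy-5-methoxyphenyl)tridecan-2-yl acetate | CCCCC[C@H](O)CCCCC[C@H](Cc1cc(O)cc(OC)c1)OC(C)=O | target

Total step count: 13. Longest linear sequence: 13 steps (1 → 25).

Steps most likely to fail

1. Step 8. The enone may be deprotonated at its γ-position and lose the C2 silyloxy group by vinylogous β-elimination before malonate has added, or the Michael addition may reverse during the hot Claisen phase. The fallback sets out from 11 and comes back at 16 by the complementary enoate/acetoacetate annulation. Cross-metathesis of 11 with methyl acrylate (same ruthenium catalyst) gives methyl (2E,5R,11S)-11-(benzyloxy)-5-[(tert-butyldimethylsilyl)oxy]hexadec-2-enoate F1. Methyl acetoacetate and NaOMe in MeOH add through the central carbon to its β-carbon to give dimethyl 2-acetyl-3-{(2R,8S)-8-(benzyloxy)-2-[(tert-butyldimethylsilyl)oxy]tridecyl}pentanedioate F2. The acetyl CH3 enolate of F2 closes onto the chain ester (C3'–C4' in place of C4'–C5') and delivers the same 16. The γ-hydrogens of an enoate are much less acidic than those of an enone and the base present is the weaker acetoacetate anion, so the elimination channel is narrowed.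

2. Step 12. The acetate may compete in the enolisation, the moisture-sensitive diene may revert to the enone before it is oxidised, or the electron-rich ring may be over-oxidised. The fallback sets out from 18 and comes back at 24 by aromatising before the acetate is installed.
   - 18 is O-methylated with Me3SiCHN2 (toluene–MeOH, 0 °C) to 19, which is now isolated.
   - LDA (THF, −78 °C) then PhSeCl gives 5-{(2R,8S)-8-(benzyloxy)-2-[(tert-butyldimethylsilyl)oxy]tridecyl}-3-methoxy-6-(phenylselanyl)cyclohex-2-en-1-one F3.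
   - H2O2/pyridine oxidises F3 to the corresponding selenoxide F4, which undergoes syn elimination and tautomerises to 3-{(2R,8S)-8-(benzyloxy)-2-[(tert-butyldimethylsilyl)oxy]tridecyl}-5-methoxyphenol F5.
   - Bu4NF gives 3-[(2R,8S)-8-(benzyloxy)-2-hydroxytridecyl]-5-methoxyphenol F6.
   - Ac2O/pyridine gives the aryl/alkyl diacetate F7.
   - Pyrrolidine (1 equiv, MeCN, 0 °C) cleaves only the activated aryl acetate by aminolysis to give 24.

3. Step 5. Facial selectivity may be incomplete, leaving a C2 epimer that is hard to remove because C2 and C8 are too far apart for the diastereomers to behave differently. The fallback sets out from 6 and comes back at 10, replacing reagent-controlled addition by a catalytic resolution. mCPBA converts 6 into 2-[(6S)-6-(benzyloxy)undecyl]oxirane as an epimer mixture F8. Hydrolytic kinetic resolution with the (R,R)-enantiomer of the cobalt acetate catalyst of step 1 and 0.55 equiv H2O leaves (2R)-2-[(6S)-6-(benzyloxy)undecyl]oxirane F9. Vinylmagnesium bromide/CuI (THF, −30 °C) opens F9 at C1 to give 10.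

Further compounds
F1 | step 8 | methyl (2E,5R,11S)-11-(benzyloxy)-5-[(tert-butyldimethylsilyl)oxy]hexadec-2-enoate | CCCCC[C@H](OCc1ccccc1)CCCCC[C@H](C/C=C/C(=O)OC)O[Si](C)(C)C(C)(C)C
F2 | step 8 | dimethyl 2-acetyl-3-{(2R,8S)-8-(benzyloxy)-2-[(tert-butyldimethylsilyl)oxy]tridecyl}pentanedioate (epimers) | CCCCC[C@H](OCc1ccccc1)CCCCC[C@H](CC(CC(=O)OC)C(C(C)=O)C(=O)OC)O[Si](C)(C)C(C)(C)C
F3 | step 12 | 5-{(2R,8S)-8-(benzyloxy)-2-[(tert-butyldimethylsilyl)oxy]tridecyl}-3-methoxy-6-(phenylselanyl)cyclohex-2-en-1-one | CCCCC[C@H](OCc1ccccc1)CCCCC[C@H](CC1CC(OC)=CC(=O)C1[Se]c1ccccc1)O[Si](C)(C)C(C)(C)C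
F4 | step 12 | selenoxide of F3 | CCCCC[C@H](OCc1ccccc1)CCCCC[C@H](CC1CC(OC)=CC(=O)C1[Se](=O)c1ccccc1)O[Si](C)(C)C(C)(C)C
F5 | step 12 | 3-{(2R,8S)-8-(benzyloxy)-2-[(tert-butyldimethylsilyl)oxy]tridecyl}-5-methoxyphenol | CCCCC[C@H](OCc1ccccc1)CCCCC[C@H](Cc1cc(O)cc(OC)c1)O[Si](C)(C)C(C)(C)C
F6 | step 12 | 3-[(2R,8S)-8-(benzyloxy)-2-hydroxytridecyl]-5-methoxyphenol | CCCCC[C@H](OCc1ccccc1)CCCCC[C@H](Cc1cc(O)cc(OC)c1)O
F7 | step 12 | (2R,8S)-1-[3-(acetyloxy)-5-methoxyphenyl]-8-(benzyloxy)tridecan-2-yl acetate | CCCCC[C@H](OCc1ccccc1)CCCCC[C@H](Cc1cc(OC(C)=O)cc(OC)c1)OC(C)=O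
F8 | step 5 | 2-[(6S)-6-(benzyloxy)undecyl]oxirane (epimers at the oxirane carbon) | CCCCC[C@H](OCc1ccccc1)CCCCCC1CO1
F9 | step 5 | (2R)-2-[(6S)-6-(benzyloxy)undecyl]oxirane | CCCCC[C@H](OCc1ccccc1)CCCCC[C@@H]1CO1
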